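Retrosynthesis: the ring D enol is first masked again as its 3-methylbut-2-enoate. The furan (ring C: O1, C2 with the isobutenyl group, C3, C4, C5 bonded to ring A) is then cut at O1–C2 and at C2=C3. This gives 3-methylbut-2-enoyl chloride and an A/B/D/E tetracycle.
Enabling feature: O1–C5–C4–C3 of the furan is a hidden enone O=C–C=CH. C5=O1 is a ring B quinone carbonyl, and C3 is the single CH carbon of ring D, β to that carbonyl and α to the ring D ketone. C3 can therefore take up a phosphine, become a stabilised ylide and reach an acyl group held on O1.
The tetracycle is cut in ring D at CH2–C(=O) (lateral Claisen) and at naphthyl–C(=O) (aryllithium plus anhydride). This leads to menadione (rings A and B and the future C3) and phthalic anhydride (ring E and both ring D carbonyl carbons).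
Forward: rings A/B are bought and masked as the dimethyl ether, ring E is attached, ring D is closed, ring B is re-oxidised, ring C is closed last, and the sacrificial ester is removed.
Stereochemistry: the target has no stereocentre and no stereogenic double bond (the isobutenyl terminus carries two methyl groups), so nothing has to be controlled.
Key step: step 7

Assumption: the tetracyclic key-step precursor and the target each belong to a set of rapidly interconverting prototropic tautomers; both are drawn in the chelated ring D enol / ring B ketone form that matches the target structure.

Step 1
Reactants: 1 menadione (2-methyl-1,4-naphthoquinone)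
Product: 3 1,4-dimethoxy-2-methylnaphthalene, via menadiol 2 (not isolated)
Conditions: Na2S2O4, Bu4NBr (cat.), THF/H2O, rt; then aq KOH, Me2SO4, rt
Reagents that add atoms: dimethyl sulfate, COS(=O)(=O)OC
Why: Dithionite reduction of the quinone followed by Williamson O-methylation of the hydroquinone in the same flask is the standard reductive methylation of naphthoquinones, and not isolating air-sensitive 2 prevents its re-oxidation.

Step 2
Reactants: 3 1,4-dimethoxy-2-methylnaphthalene
Product: 4 2-bromo-1,4-dimethoxy-3-methylnaphthalene
Conditions: Br2, CH2Cl2, 0 °C, dark
Reagents that add atoms: bromine, BrBr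
Why: Electrophilic aromatic bromination should go to C3, the only unsubstituted position of the ring that carries both methoxy groups, while cold, dark, ionic conditions leave the benzylic methyl group untouched.

Step 3
Reactants: 4 2-bromo-1,4-dimethoxy-3-methylnaphthalene; 5 phthalic anhydride
Product: 7 2-(1,4-dimethoxy-3-methyl-2-naphthoyl)benzoic acid, via aryllithium 6 (not isolated)
Conditions: n-BuLi, THF, −78 °C; cannulated into 5 (2 equiv), THF, −78 °C to rt; aq HCl
Reagents that add atoms: none
Why: Bromine–lithium exchange followed by nucleophilic ring opening of the cyclic anhydride stops at the ketone stage because the product is a lithium carboxylate whose carbonyl is flanked on both ortho positions, and inverse addition to excess 5 further suppresses a second addition.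

Step 4
Reactants: 7 2-(1,4-dimethoxy-3-methyl-2-naphthoyl)benzoic acid
Product: 8 methyl 2-(1,4-dimethoxy-3-methyl-2-naphthoyl)benzoate
Conditions: MeI, K2CO3, DMF, rt
Reagents that add atoms: iodomethane, CI
Why: SN2 O-alkylation of the carboxylate delivers the open-chain methyl ester, whereas Fischer conditions on a 2-aroylbenzoic acid could give the cyclic pseudo-ester.

Step 5
Reactants: 8 methyl 2-(1,4-dimethoxy-3-methyl-2-naphthoyl)benzoate
Product: 10 dimethoxy tetracyclic diketone (1,4-dimethoxynaphthalene bridged from C2 to C3 by C(=O)-C6H4-C(=O)-CH2), via benzylic lithium species 9 (not isolated)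
Conditions: LiN(iPr)2 (2.5 equiv), THF, −78 to 0 °C; aq HCl
Reagents that add atoms: none
Why: Lateral lithiation of the methyl group, which sits ortho to the aroyl carbonyl and next to a lithium-coordinating methoxy group, followed by an intramolecular Claisen (Dieckmann-type) acylation in a 7-exo-trig closure should form ring D, and deprotonation of the more acidic benzylic ketone by the second equivalent of base makes the closure irreversible.

Step 6
Reactants: 10 dimethoxy tetracyclic diketone
Product: 12 naphthoquinone-fused hydroxybenzotropone (chelated enol tautomer), via quinone triketone 11 (not isolated)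
Conditions: (NH4)2Ce(NO3)6 (2.5 equiv), MeCN/H2O, 0 °C
Reagents that add atoms: water, O
Why: Oxidative demethylation of a 1,4-dimethoxynaphthalene by tetravalent cerium is the standard way back to the naphthoquinone, and the CH2 group of 11, now flanked by a quinone carbon and a ketone, should enolise at once to the fully conjugated, hydrogen-bonded tropone 12.

Step 7
Reactants: 12 naphthoquinone-fused hydroxybenzotropone; 13 3-methylbut-2-enoyl chloride (two equivalents enter the product)
Product: 17 radermachol enol 3-methylbut-2-enoate, via phosphonium betaine 14 (not isolated), via bis-ester phosphonium chloride 15 (not isolated), via keto ylide 16 (not isolated)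
Conditions: PBu3 (1.2 equiv), THF, 0 °C; 13 (2.5 equiv); then Et3N (3 equiv), 0 °C to rt
Reagents that add atoms: none
Why: PBu3 adds in a phospha-Michael sense to the ring D CH carbon of 12, the β-carbon of the enone that ends in the ring B carbonyl remote from the chelated enol, and the charge lands on that oxygen to give betaine 14. That oxygen and the ring D enol oxygen are acylated by 13 to give salt 15, and Et3N then removes the proton on the phosphorus-bearing carbon, which is also α to the ring D ketone, to give the stabilised keto ylide 16. The ylide carbon attacks the carbonyl of the neighbouring aryl-type ester in a 5-exo-trig closure, and collapse of the oxaphosphetane with loss of Bu3P=O forms C2=C3 beside the O1–C2 bond made in the acylation, so ring C appears directly at the aromatic furan level. The closest known reaction type is the one-pot phosphine, acyl chloride and amine synthesis of tetrasubstituted furans from activated enones (Michael addition, O-acylation, intramolecular Wittig), a relative of the benzofuran synthesis from 2-hydroxybenzylphosphonium salts and acyl chlorides. No stereocentre survives, since the phosphorus-bearing carbon of 14 and 15 is stereogenic only in passing and becomes planar in 16. The step needs site selectivity for phosphine attack, secured because 12 has a single hydrogen-bearing electrophilic alkene carbon, and for the Wittig carbonyl, secured because only the ester on the ring B oxygen lies within a five-membered reach of the ylide carbon, while adding the amine last keeps 13 from being converted into a vinylketene before the decisive acylation.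

Step 8
Reactants: 17 radermachol enol 3-methylbut-2-enoate
Product: 18 radermachol
Conditions: K2CO3 (1.5 equiv), MeOH/CH2Cl2, 0 °C to rt; aq HCl
Reagents that add atoms: none
Why: Base-mediated transesterification cleaves this ester selectively because it is the enol ester of a strongly acidic vinylogous acid and thus an activated acyl donor, while the furan, the isobutenyl group and the ketones do not react with K2CO3 in methanol.

Compound list
1 | menadione (2-methyl-1,4-naphthoquinone) | CC1=CC(=O)c2ccccc2C1=O | starting material
2 | menadiol (2-methylnaphthalene-1,4-diol), not isolated | Cc1cc(O)c2ccccc2c1O | intermediate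
3 | 1,4-dimethoxy-2-methylnaphthalene | COc1cc(C)c(OC)c2ccccc12 | intermediate
4 | 2-bromo-1,4-dimethoxy-3-methylnaphthalene | COc1c(Br)c(C)c(OC)c2ccccc12 | intermediate
5 | phthalic anhydride | O=C1OC(=O)c2ccccc12 | starting material
6 | (1,4-dimethoxy-3-methylnaphthalen-2-yl)lithium, not isolated | [Li]c1c(C)c(OC)c2ccccc2c1OC | intermediate
7 | 2-(1,4-dimethoxy-3-methyl-2-naphthoyl)benzoic acid | COc1c(C)c(C(=O)c2ccccc2C(=O)O)c(OC)c2ccccc12 | intermediate
8 | methyl 2-(1,4-dimethoxy-3-methyl-2-naphthoyl)benzoate | COC(=O)c1ccccc1C(=O)c1c(C)c(OC)c2ccccc2c1OC | intermediate
9 | methyl 2-[3-(lithiomethyl)-1,4-dimethoxy-2-naphthoyl]benzoate, not isolated | [Li]Cc1c(OC)c2ccccc2c(OC)c1C(=O)c1ccccc1C(=O)OC | intermediate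
10 | dimethoxy tetracyclic diketone (1,4-dimethoxynaphthalene bridged from C2 to C3 by C(=O)-C6H4-C(=O)-CH2) | COc1c2CC(=O)c3ccccc3C(=O)c2c(OC)c2ccccc12 | intermediate
11 | quinone triketone (CH2 tautomer of 12), not isolated | O=C1c2ccccc2C(=O)C2=C1CC(=O)c1ccccc1C2=O | intermediate
12 | naphthoquinone-fused hydroxybenzotropone, chelated enol tautomer (ring B 1,4-dione whose two remaining carbons carry the ring D C=C(OH) and C=CH bonds) | O=C1c2ccccc2C(=O)C2=C(O)c3ccccc3C(=O)C=C12 | intermediate
13 | 3-methylbut-2-enoyl chloride | CC(C)=CC(Cl)=O | starting material
14 | phosphonium betaine (PBu3 adduct at the ring D CH carbon, ring B enolate; racemic), not isolated | CCCC[P+](CCCC)(CCCC)C1C(=O)c2ccccc2C(O)=C2C(=O)c3ccccc3C([O-])=C12 | intermediate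
15 | bis(3-methylbut-2-enoate) phosphonium chloride (racemic), not isolated | CCCC[P+](CCCC)(CCCC)C1C(=O)c2ccccc2C(OC(=O)C=C(C)C)=C2C(=O)c3ccccc3C(OC(=O)C=C(C)C)=C12.[Cl-] | intermediate
16 | keto-stabilised tributylphosphonium ylide, not isolated | CCCCP(CCCC)(CCCC)=C1C(=O)c2ccccc2C(OC(=O)C=C(C)C)=C2C(=O)c3ccccc3C(OC(=O)C=C(C)C)=C12 | intermediate
17 | radermachol enol 3-methylbut-2-enoate | CC(C)=Cc1oc2c3c(c(OC(=O)C=C(C)C)c4ccccc4c(=O)c13)C(=O)c1ccccc1-2 | intermediate
18 | radermachol | CC(C)=Cc1oc2c3c(c(O)c4ccccc4c(=O)c13)C(=O)c1ccccc1-2 | target

Total steps: 8. Longest linear sequence: 8 steps (1 to 18).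

Steps most likely to fail

Risk 1 (step 7).
- What may go wrong:
  - The ambident anion of 12 may be acylated on the ring D ketone oxygen, which removes the enone needed for phosphine attack.
  - The phosphine may be consumed by the acyl chloride.
  - The amine may deconjugate the acyl unit through a vinylketene.
  - The doubly stabilised ylide may be O-acylated, or may attack the ester carbonyl too slowly.
  - Acylation of the chelate on its ring B oxygen instead of its ring D oxygen would do no harm, because methanolysis leads to the same tautomeric set.
- Fallback: the furan would be made by classical cyclodehydration of a 2-hydroxyaryl-substituted 1,3-diketone, setting out from 10.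
  - Soft enolisation (MgBr2·OEt2, iPr2NEt, CH2Cl2) and C-acylation with 13 would give the C-acylated dimethoxy triketone F1.
  - BBr3 (CH2Cl2, −78 to 0 °C) would cleave both methyl ethers to the hydroquinone triketone F2.
  - The ring B hydroxyl of F2 next to the acylated carbon should then condense with the side-chain ketone on acidic work-up (or p-TsOH, toluene) with loss of water.
- The other hydroxyl is tied up in the chelate with the diaryl ketone. The side-chain alkene is conjugated to a carbonyl, so it is a poor partner for acid-induced cyclisation.
- No oxidant or reductant is needed, because F2 already has the oxidation level of the target. The sequence comes back to the route at 18 and bypasses steps 6 to 8.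

Risk 2 (step 5).
- What may go wrong:
  - Deprotonation of the methyl group may be too slow, because the aroyl carbonyl is twisted out of the naphthalene plane and conjugation across the naphthalene 2,3-bond is weak.
  - Hydride transfer or addition of the amide base at the diaryl ketone or the ester could then compete.
- Fallback: the order of oxidation and ring closure is reversed, setting out from 8.
  - (NH4)2Ce(NO3)6 in MeCN/H2O would give the quinone keto ester F3.
  - The methyl group of F3 is vinylogous to a ring B carbonyl and to the aroyl ketone, so it is acidic enough for DBU (THF, 0 °C, argon).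
  - The extended enolate should close onto the ester in a vinylogous Dieckmann condensation. Acidification then gives 12, where the fallback rejoins the route.
- Both quinone alkene carbons of F3 are substituted, so the base-induced Michael self-condensation typical of menadione is blocked.

Risk 3 (step 6).
- What may go wrong: one-electron over-oxidation of the activated methylene, or of the enol carbon of the product, by excess tetravalent cerium, and oxidative coupling.
- Fallback: ether cleavage and oxidation are separated, setting out from 10.
  - BBr3 (CH2Cl2, −78 °C to rt) would give the hydroquinone diketone F4.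
  - A mild two-electron oxidant (Ag2O, CH2Cl2, rt) would take F4 through 11 to 12, where the route is rejoined.

Further compounds
F1 | step 7 | C-acylated dimethoxy triketone (10 bearing a 3-methylbut-2-enoyl group on the ring D CH carbon; racemic, readily enolised) | COc1c2C(C(=O)C=C(C)C)C(=O)c3ccccc3C(=O)c2c(OC)c2ccccc12
F2 | step 7 | hydroquinone triketone (F1 with both methyl ethers cleaved; racemic, readily enolised) | CC(C)=CC(=O)C1C(=O)c2ccccc2C(=O)c2c(O)c3ccccc3c(O)c12
F3 | step 5 | quinone keto ester, methyl 2-(3-methyl-1,4-dioxo-1,4-dihydronaphthalene-2-carbonyl)benzoate | COC(=O)c1ccccc1C(=O)C1=C(C)C(=O)c2ccccc2C1=O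
F4 | step 6 | hydroquinone diketone (10 with both methyl ethers cleaved) | Oc1c2CC(=O)c3ccccc3C(=O)c2c(O)c2ccccc12
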